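**Retrosynthetic overview** (labdane numbering; target = labd-13E-ene-8α,15-diol 15-acetate)
1. End game: the C15 acetate, C13=C14 and carbons C14–C16 are added last (C13 aldehyde → terminal alkyne → Cp2ZrCl2-catalysed carboalumination/CH2O → acetate).
2. Ring B is closed in one operation that forms C5–C6 and C7–C8: the C5 N-tosylhydrazone of a monocyclic ring A ketone, a vinylboron unit (C6, C7) and the C8 methyl ketone give the Δ5-octalin-8α-ol; α-face hydrogenation then sets C5.
3. Enabling feature: C5 lies between the quaternary carbons C4 and C10 (no α-hydrogen, so its diazo derivative can only act as a carbene equivalent and the alkene can only form toward C6); C8 is a tertiary methyl carbinol placed 1,4 to C5 across C9–C10 of ring B; C6–C7 is an unsubstituted two-carbon bridge.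
4. C9–C10 and both of its stereocentres come from an enantioselective Ireland–Claisen rearrangement of the β-cyclogeranyl ester of 5-(benzyloxy)pentanoic acid; the exocyclic methylene it leaves is ozonised to the C5 ketone, and the acid becomes the C8 methyl ketone via the Weinreb amide.
5. Ring order: ring A is bought (β-cyclocitral); ring B is formed in step 8.

Key step: step 8

Remark: the bromoborane of step 3 is assumed, by analogy with 3,3-disubstituted allyl esters, to give the Z(O)-enolate; its sense of induction is not assigned in advance.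

**Step 1**
Reactants: 1 β-cyclocitral
Product: 2 β-cyclogeraniol
Conditions: NaBH4, MeOH, 0 °C
Reagents that add atoms: none
Why: Borohydride 1,2-reduction of the aldehyde; the fully substituted β-carbon blocks conjugate reduction.

**Step 2**
Reactants: 2 β-cyclogeraniol; 3 5-(benzyloxy)pentanoic acid
Product: 4 (2,6,6-trimethylcyclohex-1-en-1-yl)methyl 5-(benzyloxy)pentanoate
Conditions: DCC, DMAP (cat.), CH2Cl2, 0 °C → rt
Reagents that add atoms: none
Why: Steglich esterification of the primary allylic alcohol under acid-free conditions that do not ionise the allylic C–O bond.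

**Step 3**
Reactants: 4 (2,6,6-trimethylcyclohex-1-en-1-yl)methyl 5-(benzyloxy)pentanoate
Product: 6 (2R)-5-(benzyloxy)-2-[(1R)-1,3,3-trimethyl-2-methylidenecyclohexyl]pentanoic acid, via boron ketene acetal 5 (not isolated)
Conditions: trans-2-bromo-4,5-diphenyl-1,3-bis(p-tolylsulfonyl)-1,3,2-diazaborolidine (1.1 equiv; the enantiomer that delivers 6, made beforehand from the commercial bis-sulfonamide and BBr3), i-Pr2NEt, CH2Cl2, −78 °C; then −20 °C → rt; aqueous work-up
Reagents that add atoms: none
Why: Enantioselective Ireland–Claisen rearrangement through a chiral boron ketene acetal: the chair transition state of the Z(O)-enolate places the C11 chain pseudo-equatorial and the C10 methyl pseudo-axial, which fixes C9 relative to C10, and the C2-symmetric sulfonamide ligands on boron select the enolate face, which should fix the absolute configuration of both new stereocentres.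

**Step 4**
Reactants: 6 (2R)-5-(benzyloxy)-2-[(1R)-1,3,3-trimethyl-2-methylidenecyclohexyl]pentanoic acid
Product: 8 (2R)-5-(benzyloxy)-N-methoxy-N-methyl-2-[(1R)-1,3,3-trimethyl-2-methylidenecyclohexyl]pentanamide, via acid chloride 7 (not isolated)
Conditions: (COCl)2, DMF (cat.), CH2Cl2, 0 °C → rt; then MeNH(OMe)·HCl, pyridine, 0 °C
Reagents that add atoms: N,O-dimethylhydroxylamine hydrochloride (CNOC.Cl)
Why: Acid chloride formation and amidation give the Weinreb amide; the C9–H is flanked by the quaternary C10 and should resist ketene formation and epimerisation.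

**Step 5**
Reactants: 8 (2R)-5-(benzyloxy)-N-methoxy-N-methyl-2-[(1R)-1,3,3-trimethyl-2-methylidenecyclohexyl]pentanamide
Product: 9 (2R)-5-(benzyloxy)-N-methoxy-N-methyl-2-[(1R)-1,3,3-trimethyl-2-oxocyclohexyl]pentanamide
Conditions: O3, CH2Cl2, −78 °C; then Me2S, −78 °C → rt
Reagents that add atoms: ozone ([O-][O+]=O)
Why: Ozonolysis of the only C=C bond with reductive work-up unmasks the C5 ketone without touching a stereocentre.

**Step 6**
Reactants: 9 (2R)-5-(benzyloxy)-N-methoxy-N-methyl-2-[(1R)-1,3,3-trimethyl-2-oxocyclohexyl]pentanamide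
Product: 10 (2R)-5-(benzyloxy)-N-methoxy-N-methyl-2-[(1R)-1,3,3-trimethyl-2-(2-tosylhydrazinylidene)cyclohexyl]pentanamide
Conditions: TsNHNH2, PPTS (cat.), toluene, 4 Å MS, 90 °C
Reagents that add atoms: p-toluenesulfonyl hydrazide (Cc1ccc(cc1)S(=O)(=O)NN)
Why: Acid-catalysed hydrazone condensation at the only ketone (the Weinreb amide does not condense), a reaction known for ketones flanked by two quaternary carbons such as fenchone.

**Step 7**
Reactants: 10 (2R)-5-(benzyloxy)-N-methoxy-N-methyl-2-[(1R)-1,3,3-trimethyl-2-(2-tosylhydrazinylidene)cyclohexyl]pentanamide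
Product: 11 (3R)-6-(benzyloxy)-3-[(1R)-1,3,3-trimethyl-2-(2-tosylhydrazinylidene)cyclohexyl]hexan-2-one
Conditions: MeMgBr (3 equiv), THF, −20 → 0 °C; then aq. NH4Cl
Reagents that add atoms: methylmagnesium bromide (C[Mg]Br)
Why: Weinreb ketone synthesis: the first equivalent of MeMgBr deprotonates the sulfonylhydrazone N–H, the chelated tetrahedral adduct prevents over-addition, and the hydrazone anion, which has no α-hydrogen, cannot undergo Shapiro elimination.

**Step 8**
Reactants: 11 (3R)-6-(benzyloxy)-3-[(1R)-1,3,3-trimethyl-2-(2-tosylhydrazinylidene)cyclohexyl]hexan-2-one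
Product: 14 (1R,2R,8aR)-1-[3-(benzyloxy)propyl]-2,5,5,8a-tetramethyl-1,2,3,5,6,7,8,8a-octahydronaphthalen-2-ol, via diazoalkane 12 (not isolated), via tertiary allylboron species 13 (not isolated)
Conditions: 2,4,6-trivinylboroxine·pyridine, K2CO3, dry 1,4-dioxane, 110 °C; then H2O
Reagents that add atoms: 2,4,6-trivinylboroxine–pyridine complex (C=CB1OB(C=C)OB(C=C)O1.c1ccncc1)
Why: Proposed new method: K2CO3 converts the sulfonylhydrazone into diazoalkane 12, whose C5 attacks boron of the vinylboroxine and then receives the vinyl group by 1,2-shift with loss of N2 (C5–C6 formed), giving the tertiary allylboron species 13; 13 adds through its γ-carbon C7 to the tethered C8 ketone (C7–C8 formed, double bond moving to C5=C6), and hydrolysis of the B–O8 bond gives 14. The closest known reaction type is the Barluenga-type reductive coupling of N-tosylhydrazones with alkenylboronic acids, whose transient allylboronic acids are known to allylate aldehydes between molecules and nitriles in domino carbocyclisations; trapping by a tethered ketone that leaves the new alkene inside the ring has not been shown. Ring B is closed as a six-membered carbocycle by intramolecular carbonyl allylboration through a closed, boat-shaped six-membered B–O transition state bridged by C9–C10 (a bicyclo[2.2.2]octene-like array). C8 is the only new stereocentre: the breaking C5–B bond must be aligned with the forming C5=C6 π bond, hence axial on ring A, and it should take the α face anti to the β-axial methyls on C10 and C4, so the boron bridge delivers O8 on the α face and leaves the C8 methyl β (C9 and C10 are untouched, C5 becomes trigonal). The step needs boron capture of the hindered diazoalkane faster than carbene formation, and C7 attack faster than 1,3-borotropic shift or protodeboronation; the first is served by excess Lewis-acidic boroxine and the absence of any α-hydrogen at C5, the second by dry conditions and by the 1,4-placement of the ketone, since the rearranged primary allylboron could only close a cyclobutane.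

**Step 9**
Reactants: 14 (1R,2R,8aR)-1-[3-(benzyloxy)propyl]-2,5,5,8a-tetramethyl-1,2,3,5,6,7,8,8a-octahydronaphthalen-2-ol
Product: 15 (1R,2R,4aS,8aS)-1-(3-hydroxypropyl)-2,5,5,8a-tetramethyldecahydronaphthalen-2-ol
Conditions: H2 (10 bar), Pd(OH)2/C, EtOH, rt
Reagents that add atoms: none
Why: Heterogeneous hydrogenation should add H2 to C5=C6 from the α face, because the β face is shielded by the axial methyls on C10, C4 and C8 (as known for 4,4,10-trimethyl-Δ5-octalins), which sets the trans ring fusion at C5, while the benzyl ether is hydrogenolysed in the same operation.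

**Step 10**
Reactants: 15 (1R,2R,4aS,8aS)-1-(3-hydroxypropyl)-2,5,5,8a-tetramethyldecahydronaphthalen-2-ol
Product: 16 3-[(1R,2R,4aS,8aS)-2-hydroxy-2,5,5,8a-tetramethyldecahydronaphthalen-1-yl]propanal
Conditions: Dess–Martin periodinane (1.1 equiv), CH2Cl2, 0 °C
Reagents that add atoms: none
Why: Dess–Martin oxidation of the primary alcohol; the tertiary C8 alcohol cannot be oxidised and the aldehyde is expected to equilibrate with its six-membered lactol.

**Step 11**
Reactants: 16 3-[(1R,2R,4aS,8aS)-2-hydroxy-2,5,5,8a-tetramethyldecahydronaphthalen-1-yl]propanal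
Product: 17 (1R,2R,4aS,8aS)-1-(but-3-yn-1-yl)-2,5,5,8a-tetramethyldecahydronaphthalen-2-ol
Conditions: dimethyl (1-diazo-2-oxopropyl)phosphonate, K2CO3, MeOH, 0 °C → rt
Reagents that add atoms: dimethyl (1-diazo-2-oxopropyl)phosphonate (CC(=O)C(=[N+]=[N-])P(=O)(OC)OC)
Why: Ohira–Bestmann (Seyferth–Gilbert) homologation converts the aldehyde, released from the lactol under the basic conditions, into the terminal alkyne with one added carbon (C14).

**Step 12**
Reactants: 17 (1R,2R,4aS,8aS)-1-(but-3-yn-1-yl)-2,5,5,8a-tetramethyldecahydronaphthalen-2-ol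
Product: 19 (1R,2R,4aS,8aS)-1-[(3E)-5-hydroxy-3-methylpent-3-en-1-yl]-2,5,5,8a-tetramethyldecahydronaphthalen-2-ol, via alkenylalane 18 (not isolated)
Conditions: Me3Al (4 equiv), Cp2ZrCl2 (0.2 equiv), CH2Cl2, 0 °C → rt; then n-BuLi, THF, −78 °C; (CH2O)n, −78 °C → rt; aq. Rochelle salt
Reagents that add atoms: trimethylaluminium (C[Al](C)C); formaldehyde from paraformaldehyde (C=O)
Why: Negishi carboalumination adds CH3 and Al syn across the terminal alkyne (methyl to C13), and the alkenylalanate is trapped by formaldehyde with retention, which sets the 13E double bond.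

**Step 13**
Reactants: 19 (1R,2R,4aS,8aS)-1-[(3E)-5-hydroxy-3-methylpent-3-en-1-yl]-2,5,5,8a-tetramethyldecahydronaphthalen-2-ol
Product: 20 (2E)-5-[(1R,2R,4aS,8aS)-2-hydroxy-2,5,5,8a-tetramethyldecahydronaphthalen-1-yl]-3-methylpent-2-en-1-yl acetate
Conditions: Ac2O, pyridine, DMAP (cat.), CH2Cl2, 0 °C
Reagents that add atoms: acetic anhydride (CC(=O)OC(C)=O)
Why: DMAP-catalysed acetylation is selective for the primary allylic alcohol over the hindered tertiary C8 alcohol.

**Compound list**
1 | β-cyclocitral (2,6,6-trimethylcyclohex-1-ene-1-carbaldehyde) | CC1=C(C=O)C(C)(C)CCC1 | starting material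
2 | β-cyclogeraniol ((2,6,6-trimethylcyclohex-1-en-1-yl)methanol) | CC1=C(CO)C(C)(C)CCC1 | intermediate
3 | 5-(benzyloxy)pentanoic acid (commercial) | OC(=O)CCCCOCc1ccccc1 | starting material
4 | (2,6,6-trimethylcyclohex-1-en-1-yl)methyl 5-(benzyloxy)pentanoate | CC1=C(COC(=O)CCCCOCc2ccccc2)C(C)(C)CCC1 | intermediate
5 | Z(O)-boron ketene acetal of 4 (C11 chain cis to O–B; boron carries the trans-4,5-diphenyl-1,3-ditosyl-1,3,2-diazaborolidine ring as one enantiomer, whose stereocentres the SMILES omits) | c1ccccc1COCCC/C=C(\OB2N(S(=O)(=O)c3ccc(C)cc3)C(c3ccccc3)C(c3ccccc3)N2S(=O)(=O)c2ccc(C)cc2)/OCC2=C(C)CCCC2(C)C | intermediate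
6 | (2R)-5-(benzyloxy)-2-[(1R)-1,3,3-trimethyl-2-methylidenecyclohexyl]pentanoic acid | c1ccccc1COCCC[C@@H](C(=O)O)[C@@]1(C)CCCC(C)(C)C1=C | intermediate
7 | (2R)-5-(benzyloxy)-2-[(1R)-1,3,3-trimethyl-2-methylidenecyclohexyl]pentanoyl chloride | c1ccccc1COCCC[C@@H](C(=O)Cl)[C@@]1(C)CCCC(C)(C)C1=C | intermediate
8 | (2R)-5-(benzyloxy)-N-methoxy-N-methyl-2-[(1R)-1,3,3-trimethyl-2-methylidenecyclohexyl]pentanamide | c1ccccc1COCCC[C@@H](C(=O)N(C)OC)[C@@]1(C)CCCC(C)(C)C1=C | intermediate
9 | (2R)-5-(benzyloxy)-N-methoxy-N-methyl-2-[(1R)-1,3,3-trimethyl-2-oxocyclohexyl]pentanamide | c1ccccc1COCCC[C@@H](C(=O)N(C)OC)[C@@]1(C)CCCC(C)(C)C1=O | intermediate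
10 | (2R)-5-(benzyloxy)-N-methoxy-N-methyl-2-[(1R)-1,3,3-trimethyl-2-(2-tosylhydrazinylidene)cyclohexyl]pentanamide | c1ccccc1COCCC[C@@H](C(=O)N(C)OC)[C@@]1(C)CCCC(C)(C)C1=NNS(=O)(=O)c1ccc(C)cc1 | intermediate
11 | (3R)-6-(benzyloxy)-3-[(1R)-1,3,3-trimethyl-2-(2-tosylhydrazinylidene)cyclohexyl]hexan-2-one | c1ccccc1COCCC[C@@H](C(C)=O)[C@@]1(C)CCCC(C)(C)C1=NNS(=O)(=O)c1ccc(C)cc1 | intermediate
12 | (3R)-6-(benzyloxy)-3-[(1R)-2-diazo-1,3,3-trimethylcyclohexyl]hexan-2-one | c1ccccc1COCCC[C@@H](C(C)=O)[C@@]1(C)CCCC(C)(C)C1=[N+]=[N-] | intermediate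
13 | tertiary allylboronic acid (drawn as free B(OH)2, boroxine-bound in the flask): C5 carries vinyl and boron, boron trans to the C10 methyl | c1ccccc1COCCC[C@@H](C(C)=O)[C@@]1(C)CCCC(C)(C)[C@@]1(C=C)B(O)O | intermediate
14 | (1R,2R,8aR)-1-[3-(benzyloxy)propyl]-2,5,5,8a-tetramethyl-1,2,3,5,6,7,8,8a-octahydronaphthalen-2-ol | c1ccccc1COCCC[C@@H]1[C@@]2(C)CCCC(C)(C)C2=CC[C@@]1(C)O | intermediate
15 | (1R,2R,4aS,8aS)-1-(3-hydroxypropyl)-2,5,5,8a-tetramethyldecahydronaphthalen-2-ol | OCCC[C@@H]1[C@@]2(C)CCCC(C)(C)[C@@H]2CC[C@@]1(C)O | intermediate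
16 | 3-[(1R,2R,4aS,8aS)-2-hydroxy-2,5,5,8a-tetramethyldecahydronaphthalen-1-yl]propanal (in equilibrium with its lactol) | O=CCC[C@@H]1[C@@]2(C)CCCC(C)(C)[C@@H]2CC[C@@]1(C)O | intermediate
17 | (1R,2R,4aS,8aS)-1-(but-3-yn-1-yl)-2,5,5,8a-tetramethyldecahydronaphthalen-2-ol | C#CCC[C@@H]1[C@@]2(C)CCCC(C)(C)[C@@H]2CC[C@@]1(C)O | intermediate
18 | (E)-alkenyl(dimethyl)alane of 17 (Al on C14 cis to the new C13 methyl; C8 oxygen as its dimethylaluminium alkoxide) | C[Al](C)/C=C(\C)CC[C@@H]1[C@@]2(C)CCCC(C)(C)[C@@H]2CC[C@@]1(C)O[Al](C)C | intermediate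
19 | (1R,2R,4aS,8aS)-1-[(3E)-5-hydroxy-3-methylpent-3-en-1-yl]-2,5,5,8a-tetramethyldecahydronaphthalen-2-ol (labd-13E-ene-8α,15-diol) | OC/C=C(\C)CC[C@@H]1[C@@]2(C)CCCC(C)(C)[C@@H]2CC[C@@]1(C)O | intermediate
20 | (2E)-5-[(1R,2R,4aS,8aS)-2-hydroxy-2,5,5,8a-tetramethyldecahydronaphthalen-1-yl]-3-methylpent-2-en-1-yl acetate | CC(=O)OC/C=C(\C)CC[C@@H]1[C@@]2(C)CCCC(C)(C)[C@@H]2CC[C@@]1(C)O | target

**Totals**
Total step count: 13. Longest linear sequence: 13 steps (1 → 20); compound 3 is bought.

**Steps most likely to fail**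

1. Step 8 (proposed new method). What may go wrong: loss of nitrogen from the hindered diazoalkane to a carbene before boron capture (alkyl shift, C–H insertion or carbonyl ylide formation with the ketone); 1,3-borotropic shift or protodeboronation of the allylboron species before the boat transition state is reached; base-mediated epimerisation at C9. Fallback (known chemistry, ring B closed stepwise by a 6-endo radical cyclisation): it sets out from Weinreb amide 8 and returns at diol 15. MeMgBr converts 8 into (3R)-6-(benzyloxy)-3-[(1R)-1,3,3-trimethyl-2-methylidenecyclohexyl]hexan-2-one F1. Kinetic enolisation at the methyl group (LiN(i-Pr)2, TMSCl, −78 °C) and NBS give the bromomethyl ketone (3R)-6-(benzyloxy)-1-bromo-3-[(1R)-1,3,3-trimethyl-2-methylidenecyclohexyl]hexan-2-one F2. Bu3SnH/AIBN (slow addition, benzene, 80 °C) generates the α-keto radical, which should cyclise 6-endo onto the C5 exocyclic methylene (its CH2 becomes C6); hydrogen transfer to the C5 radical from the open α face should give the trans-decalone (1R,4aS,8aS)-1-[3-(benzyloxy)propyl]-5,5,8a-trimethyloctahydronaphthalen-2(1H)-one F3. Wittig methylenation (Ph3P=CH2, toluene, 80 °C) gives the 8(17)-exocyclic alkene F4 (the 2-methylidene analogue of F3 with unchanged ring configuration). Oxymercuration–demercuration (Hg(OAc)2, THF–H2O; then NaBH4), with equatorial delivery of oxygen as is usual for labd-8(17)-enes, gives (1R,2R,4aS,8aS)-1-[3-(benzyloxy)propyl]-2,5,5,8a-tetramethyldecahydronaphthalen-2-ol F5. Hydrogenolysis (H2, Pd(OH)2/C) gives 15.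

2. Step 6. What may go wrong: incomplete condensation at the carbonyl flanked by two quaternary carbons. Fallback: it sets out from keto amide 9 and returns at hydrazone 10. The much smaller hydrazine is condensed first (N2H4·H2O, AcOH cat., EtOH, 80 °C) to give the free hydrazone (2R)-5-(benzyloxy)-2-[(1R)-2-hydrazinylidene-1,3,3-trimethylcyclohexyl]-N-methoxy-N-methylpentanamide F8, which is then N-sulfonylated (TsCl, pyridine, 0 °C) to 10.

3. Step 3. What may go wrong: slow rearrangement of the hindered boron ketene acetal at low temperature, with erosion of enolate geometry or of facial control (poor diastereo- or enantioselectivity). Fallback: it sets out from ester 4 and returns at acid 6. An Ireland–Claisen rearrangement with achiral reagents (LiN(i-Pr)2, THF–HMPA, TMSCl, −78 → 60 °C) through the Z(O)-silyl ketene acetal should give the racemic acid F6 with the same relative configuration. Classical resolution follows: the 1-phenylethylammonium salt of 6 F7 is crystallised (amine enantiomer chosen to give the less soluble pair with 6) and acidified to 6.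

**Further compounds**
F1 | step 8 | (3R)-6-(benzyloxy)-3-[(1R)-1,3,3-trimethyl-2-methylidenecyclohexyl]hexan-2-one | c1ccccc1COCCC[C@@H](C(C)=O)[C@@]1(C)CCCC(C)(C)C1=C
F2 | step 8 | (3R)-6-(benzyloxy)-1-bromo-3-[(1R)-1,3,3-trimethyl-2-methylidenecyclohexyl]hexan-2-one | c1ccccc1COCCC[C@@H](C(=O)CBr)[C@@]1(C)CCCC(C)(C)C1=C
F3 | step 8 | (1R,4aS,8aS)-1-[3-(benzyloxy)propyl]-5,5,8a-trimethyloctahydronaphthalen-2(1H)-one | c1ccccc1COCCC[C@@H]1[C@@]2(C)CCCC(C)(C)[C@@H]2CCC1=O
F4 | step 8 | 8(17)-exocyclic alkene (2-methylidene analogue of F3, ring configuration unchanged) | c1ccccc1COCCC[C@@H]1[C@@]2(C)CCCC(C)(C)[C@@H]2CCC1=C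
F5 | step 8 | (1R,2R,4aS,8aS)-1-[3-(benzyloxy)propyl]-2,5,5,8a-tetramethyldecahydronaphthalen-2-ol | c1ccccc1COCCC[C@@H]1[C@@]2(C)CCCC(C)(C)[C@@H]2CC[C@@]1(C)O
F6 | step 3 | racemic acid (6 together with its enantiomer) | c1ccccc1COCCC[C@@H](C(=O)O)[C@@]1(C)CCCC(C)(C)C1=C.c1ccccc1COCCC[C@H](C(=O)O)[C@]1(C)CCCC(C)(C)C1=C
F7 | step 3 | 1-phenylethylammonium salt of 6 (the SMILES omits the configuration of the enantiopure amine) | c1ccccc1COCCC[C@@H](C(=O)[O-])[C@@]1(C)CCCC(C)(C)C1=C.CC([NH3+])c1ccccc1
F8 | step 6 | (2R)-5-(benzyloxy)-2-[(1R)-2-hydrazinylidene-1,3,3-trimethylcyclohexyl]-N-methoxy-N-methylpentanamide | c1ccccc1COCCC[C@@H](C(=O)N(C)OC)[C@@]1(C)CCCC(C)(C)C1=NN
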